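The 1,2-dioxolane ring (O1–O2–C3–C4–C5) holds two quaternary carbons, C3 and C5, bridged by the single methylene C4, and C5 starts its side chain with a CH2 group (C1'). The key step exploits this. The ring is cut at C3–C4 and O1–C5 into a C3–O2–O1 peroxycarbenium ion and a methallylsilane whose CH2Si group is C1'. One enantioselective [3+2] annulation makes both bonds, the ring and both stereocentres. Its precursors are the racemic methoxy triethylsilylperoxy ketal of methyl acetoacetate, which loses its stereocentre on ionisation, and methallyl(dimethyl)phenylsilane. Silicon then becomes oxygen, and a Wittig reaction adds the remaining nine chain carbons.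

Key step: step 4

Remarks on the chemistry (assumptions)
- **Configuration:** the target is (3R,5S), with the C5 chain and the C3 CH2CO2H group on opposite ring faces. The annulation product and every later intermediate up to the alkene have the same spatial arrangement but read (3R,5R). This is because CH2Si, CH2O, CHO and CH=CH outrank C4 at C5, whereas a saturated chain does not.
- **Chain length:** C1' (the former CH2Si carbon) plus the nine carbons of the phenylnonyl ylide give the ten CH2 groups of the target.
- **Catalyst:** the squaramide of step 4 is the unlike diastereomer of 3-{[3,5-bis(trifluoromethyl)phenyl]amino}-4-({3,3-dimethyl-1-oxo-1-[2-(phenanthren-9-yl)pyrrolidin-1-yl]butan-2-yl}amino)cyclobut-3-ene-1,2-dione. Its SMILES, which omits the configuration of both stereocentres, is O=C1C(=O)C(Nc2cc(cc(c2)C(F)(F)F)C(F)(F)F)=C1NC(C(=O)N1CCCC1c1cc2ccccc2c2ccccc12)C(C)(C)C. It belongs to a known catalyst class, is made separately and is not counted. The enantiomer that delivers (3R) is the one used.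
- **Lewis acid:** Et3SiOTf is used because every turnover releases Et3Si+, so the acid stays one species throughout. Its loading is kept just below that of the squaramide, so that no unbound silyl triflate runs a racemic background reaction.
- **Silyl handle:** PhMe2Si is kept. Bulkier oxidisable silyl groups would favour ring closure, but their unmasking needs strong acid or fluoride. The tertiary C5–O1 bond beta to silicon and the beta-peroxy ester would not tolerate either.
- **Alkene geometry:** the Wittig alkene is drawn as the Z isomer expected from a non-stabilised ylide. Its geometry has no consequence, since the double bond is saturated in the next step.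
- **Handling:** all peroxides are handled on small scale behind a shield and concentrated below 25 °C.

Step 1
Reactants: 1 2-methylallylmagnesium chloride (commercial solution in THF); 2 chloro(dimethyl)phenylsilane
Product: 3 dimethyl(2-methylprop-2-en-1-yl)phenylsilane
Conditions: THF, 0 °C → rt
Reagents that add atoms: none
Why: Nucleophilic substitution at silicon by an allylic Grignard reagent, in which allylic transposition of the symmetrical methallyl group leads to the same product, so only one allylsilane can form.

Step 2
Reactants: 4 methyl 3-methylbut-3-enoate (catalogue compound)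
Product: 6 methyl 3-hydroperoxy-3-methoxybutanoate (racemic), via carbonyl oxide 5 (not isolated)
Conditions: O3, MeOH/CH2Cl2, −78 °C; O2 purge; no reductive work-up
Reagents that add atoms: ozone, [O-][O+]=O; methanol, CO
Why: Criegee ozonolysis in a participating solvent, in which cycloreversion of the ozone adduct of a 1,1-disubstituted alkene releases formaldehyde and leaves the carbonyl oxide 5 on the substituted carbon, methanol adds to it, and the cold neutral medium avoids the second OMe/OOH exchange and the closure of OOH onto the ester that acid-catalysed perketalisation of a beta-keto ester ketal with H2O2 would invite; the new stereocentre is racemic and is erased in step 4.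

Step 3
Reactants: 6 methyl 3-hydroperoxy-3-methoxybutanoate
Product: 7 methyl 3-methoxy-3-[(triethylsilyl)peroxy]butanoate (racemic)
Conditions: Et3SiCl, imidazole, CH2Cl2, 0 °C
Reagents that add atoms: chlorotriethylsilane, CC[Si](Cl)(CC)CC
Why: O-silylation of a hydroperoxide, which is more acidic than an alcohol and is therefore silylated quickly with a mild base at 0 °C, before the peroxy oxygen can attack the ester.

Step 4
Reactants: 7 methyl 3-methoxy-3-[(triethylsilyl)peroxy]butanoate; 3 dimethyl(2-methylprop-2-en-1-yl)phenylsilane
Product: 10 methyl 2-[(3R,5R)-5-{[dimethyl(phenyl)silyl]methyl}-3,5-dimethyl-1,2-dioxolan-3-yl]acetate, via peroxycarbenium triflate 8 (not isolated), via beta-silyl cation triflate 9 (not isolated)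
Conditions: 3 (2 equiv), squaramide (10 mol %, whichever enantiomer leads to the 3R series), Et3SiOTf (8 mol %), 4 Å molecular sieves, t-BuOMe, −78 °C
Reagents that add atoms: none
Why: Proposed new method: the squaramide binds the triflate of Et3SiOTf through its two N–H bonds and so raises the Lewis acidity of silicon, which takes the methoxy group of 7 as Et3SiOMe, and both enantiomers of 7 collapse to the same planar peroxycarbenium ion 8, held as an ion pair with the chiral squaramide-bound triflate. The CH2 terminus of 3 adds to C3 (C3–C4 bond) to give the tertiary cation 9, stabilised by hyperconjugation with the neighbouring C–Si bond, and the silylated peroxide oxygen O1 captures C5 (O1–C5 bond) and passes Et3Si+ back to triflate, which closes the catalytic cycle. The closest known reaction types are the racemic SnCl4-promoted [3+2] annulation of triethylsilylperoxy ketals with alkenes and allylsilanes and the enantioselective addition of silicon-based nucleophiles to acetals under hydrogen-bond-donor and silyl triflate co-catalysis; their combination on a peroxycarbenium ion is untested. The 1,2-dioxolane closes in a stepwise cationic fashion, formally a 5-exo-tet opening of the silicon-bridged form of 9 by O1 anti to silicon, and no 1,2-silyl shift intervenes because it would trade a tertiary for a primary cation. C3 is set in the C–C bond formation by the face of 8 that the chiral anion leaves open, the ester carbonyl offering the catalyst a second contact that tells CH2CO2Me from CH3, and C5 is set relative to C3 in the closure, in which the large CH2SiMe2Ph group should take the ring face opposite to CH2CO2Me. The step needs ring closure to outrun loss of the silyl group (Hosomi–Sakurai allylation) and loss of a C2 proton from 8, which the five-atom tether, the low silaphilicity of hydrogen-bonded triflate compared with chloride, the absence of base and the low temperature should secure, while excess 3 consumes stray TfOH.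

Step 5
Reactants: 10 methyl 2-[(3R,5R)-5-{[dimethyl(phenyl)silyl]methyl}-3,5-dimethyl-1,2-dioxolan-3-yl]acetate
Product: 13 methyl 2-[(3R,5R)-5-(hydroxymethyl)-3,5-dimethyl-1,2-dioxolan-3-yl]acetate, via acetoxysilane 11 (not isolated), via acetoxysilyl ether 12 (not isolated)
Conditions: KBr, AcOOH (in AcOH), NaOAc, AcOH, 0 °C → rt; aqueous work-up
Reagents that add atoms: peracetic acid, CC(=O)OO
Why: One-pot Fleming–Tamao oxidation, in which positive bromine made from KBr and the peracid removes the phenyl group by ipso substitution (11), the peracid adds to silicon and the CH2 group migrates from Si to O (12), and water frees the alcohol, while the peroxide is inert to peracid, the acetate buffer keeps the medium too weakly acidic to ionise C5–O1, no alkoxide is formed next to the O–O bond, and neither stereocentre takes part.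

Step 6
Reactants: 13 methyl 2-[(3R,5R)-5-(hydroxymethyl)-3,5-dimethyl-1,2-dioxolan-3-yl]acetate
Product: 14 methyl 2-[(3R,5R)-5-formyl-3,5-dimethyl-1,2-dioxolan-3-yl]acetate
Conditions: Dess–Martin periodinane, CH2Cl2, 0 °C → rt
Reagents that add atoms: none
Why: Dess–Martin oxidation runs under non-basic, non-reducing conditions that leave the O–O bond and the ester alone, and the aldehyde has no alpha hydrogen, so C5 cannot epimerise.

Step 7
Reactants: 15 9-phenylnonan-1-ol
Product: 16 (9-bromononyl)benzene
Conditions: CBr4, PPh3, CH2Cl2, 0 °C
Reagents that add atoms: carbon tetrabromide, BrC(Br)(Br)Br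
Why: Appel reaction, an SN2 displacement of an alkoxyphosphonium ion by bromide at an unhindered primary carbon under neutral conditions.

Step 8
Reactants: 16 (9-bromononyl)benzene
Product: 17 triphenyl(9-phenylnonyl)phosphonium bromide
Conditions: PPh3, MeCN, reflux
Reagents that add atoms: triphenylphosphine, c1ccccc1P(c1ccccc1)c1ccccc1
Why: SN2 quaternisation of triphenylphosphine by a primary alkyl bromide, which goes to completion in a hot polar solvent.

Step 9
Reactants: 17 triphenyl(9-phenylnonyl)phosphonium bromide; 14 methyl 2-[(3R,5R)-5-formyl-3,5-dimethyl-1,2-dioxolan-3-yl]acetate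
Product: 19 methyl 2-{(3R,5R)-3,5-dimethyl-5-[(1Z)-10-phenyldec-1-en-1-yl]-1,2-dioxolan-3-yl}acetate, via phosphonium ylide 18 (not isolated)
Conditions: 17 (1.3 equiv), NaN(SiMe3)2 (1.2 equiv), THF, 0 °C; then 14, −78 → 0 °C
Reagents that add atoms: none
Why: Wittig olefination, in which the lithium-free non-stabilised ylide 18 should add to the non-enolisable aldehyde by direct [2+2] cycloaddition to an oxaphosphetane at −78 °C faster than it deprotonates C2 or attacks the hindered O–O bond, the salt being kept in excess over the base so that no amide remains, and C5 is not touched.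

Step 10
Reactants: 19 methyl 2-{(3R,5R)-3,5-dimethyl-5-[(1Z)-10-phenyldec-1-en-1-yl]-1,2-dioxolan-3-yl}acetate
Product: 20 methyl 2-[(3R,5S)-3,5-dimethyl-5-(10-phenyldecyl)-1,2-dioxolan-3-yl]acetate
Conditions: KO2CN=NCO2K (excess, in portions), AcOH, MeOH, 0 °C → rt
Reagents that add atoms: none
Why: Diimide reduction, a concerted syn transfer of two hydrogens to the C=C bond that does not reduce O–O bonds, esters or arenes as catalytic hydrogenation would, with no stereocentre touched and the C5 descriptor changing from R to S only because the saturated chain now ranks below C4.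

Step 11
Reactants: 20 methyl 2-[(3R,5S)-3,5-dimethyl-5-(10-phenyldecyl)-1,2-dioxolan-3-yl]acetate
Product: 22 andavadoic acid, via lithium carboxylate 21 (not isolated)
Conditions: LiOH, THF/H2O, 0 °C → rt; then 1 M HCl, 0 °C
Reagents that add atoms: lithium hydroxide, [Li+].[OH-]
Why: Saponification of an unhindered methyl ester, the customary release of 1,2-dioxolane-3-acetic acids, in which hydroxide attack at the carbonyl outruns deprotonation at C2 and the resulting carboxylate is then protected against retro-oxa-Michael ring opening, while both quaternary stereocentres cannot epimerise.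

Compound list
1 | 2-methylallylmagnesium chloride | C=C(C)C[Mg]Cl | starting material
2 | chloro(dimethyl)phenylsilane | C[Si](C)(Cl)c1ccccc1 | starting material
3 | dimethyl(2-methylprop-2-en-1-yl)phenylsilane | C=C(C)C[Si](C)(C)c1ccccc1 | intermediate
4 | methyl 3-methylbut-3-enoate | C=C(C)CC(=O)OC | starting material
5 | carbonyl oxide of methyl acetoacetate | CC(CC(=O)OC)=[O+][O-] | intermediate
6 | methyl 3-hydroperoxy-3-methoxybutanoate (racemic) | COC(C)(CC(=O)OC)OO | intermediate
7 | methyl 3-methoxy-3-[(triethylsilyl)peroxy]butanoate (racemic) | COC(C)(CC(=O)OC)OO[Si](CC)(CC)CC | intermediate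
8 | (4-methoxy-4-oxobutan-2-ylidene)[(triethylsilyl)oxy]oxonium triflate | CC(CC(=O)OC)=[O+]O[Si](CC)(CC)CC.[O-]S(=O)(=O)C(F)(F)F | intermediate
9 | (4R)-1-[dimethyl(phenyl)silyl]-6-methoxy-2,4-dimethyl-6-oxo-4-[(triethylsilyl)peroxy]hexan-2-ylium triflate | C[C+](C[Si](C)(C)c1ccccc1)C[C@](C)(CC(=O)OC)OO[Si](CC)(CC)CC.[O-]S(=O)(=O)C(F)(F)F | intermediate
10 | methyl 2-[(3R,5R)-5-{[dimethyl(phenyl)silyl]methyl}-3,5-dimethyl-1,2-dioxolan-3-yl]acetate | C[C@]1(C[Si](C)(C)c2ccccc2)C[C@](C)(CC(=O)OC)OO1 | intermediate
11 | methyl 2-[(3R,5R)-5-{[acetoxy(dimethyl)silyl]methyl}-3,5-dimethyl-1,2-dioxolan-3-yl]acetate | C[C@]1(C[Si](C)(C)OC(C)=O)C[C@](C)(CC(=O)OC)OO1 | intermediate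
12 | methyl 2-[(3R,5R)-5-({[acetoxy(dimethyl)silyl]oxy}methyl)-3,5-dimethyl-1,2-dioxolan-3-yl]acetate | C[C@]1(CO[Si](C)(C)OC(C)=O)C[C@](C)(CC(=O)OC)OO1 | intermediate
13 | methyl 2-[(3R,5R)-5-(hydroxymethyl)-3,5-dimethyl-1,2-dioxolan-3-yl]acetate | C[C@]1(CO)C[C@](C)(CC(=O)OC)OO1 | intermediate
14 | methyl 2-[(3R,5R)-5-formyl-3,5-dimethyl-1,2-dioxolan-3-yl]acetate | C[C@]1(C=O)C[C@](C)(CC(=O)OC)OO1 | intermediate
15 | 9-phenylnonan-1-ol | OCCCCCCCCCc1ccccc1 | starting material
16 | (9-bromononyl)benzene | BrCCCCCCCCCc1ccccc1 | intermediate
17 | triphenyl(9-phenylnonyl)phosphonium bromide | [Br-].c1ccccc1CCCCCCCCC[P+](c1ccccc1)(c1ccccc1)c1ccccc1 | intermediate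
18 | triphenyl(9-phenylnonylidene)phosphorane | c1ccccc1CCCCCCCCC=P(c1ccccc1)(c1ccccc1)c1ccccc1 | intermediate
19 | methyl 2-{(3R,5R)-3,5-dimethyl-5-[(1Z)-10-phenyldec-1-en-1-yl]-1,2-dioxolan-3-yl}acetate | C[C@]1(/C=C\CCCCCCCCc2ccccc2)C[C@](C)(CC(=O)OC)OO1 | intermediate
20 | methyl 2-[(3R,5S)-3,5-dimethyl-5-(10-phenyldecyl)-1,2-dioxolan-3-yl]acetate | C[C@]1(CCCCCCCCCCc2ccccc2)C[C@](C)(CC(=O)OC)OO1 | intermediate
21 | lithium 2-[(3R,5S)-3,5-dimethyl-5-(10-phenyldecyl)-1,2-dioxolan-3-yl]acetate | [Li+].C[C@]1(CCCCCCCCCCc2ccccc2)C[C@](C)(CC(=O)[O-])OO1 | intermediate
22 | andavadoic acid, 2-[(3R,5S)-3,5-dimethyl-5-(10-phenyldecyl)-1,2-dioxolan-3-yl]acetic acid | C[C@]1(CCCCCCCCCCc2ccccc2)C[C@](C)(CC(=O)O)OO1 | target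

Total step count: 11.
Longest linear sequence: 8 steps (2, 3, 4, 5, 6, 9, 10, 11).

Steps most likely to fail

**Step 4.** Several processes may go wrong:
- loss of the silyl group from the cation before O1 closes the ring (plain allylation);
- loss of a C2 proton from the ester-flanked peroxycarbenium ion;
- weak discrimination of the two faces of C3 by the ion pair;
- a weak trans preference in the closure.

The fallback takes stereocontrol out of the bond-forming event and uses known chemistry. It sets out from 7 and 3, which are combined with stoichiometric SnCl4 in CH2Cl2 at −78 °C. This is the established racemic annulation of triethylsilylperoxy ketals with allylsilanes. The trans-dioxolane should form as a racemate, that is 10 together with its mirror image, methyl 2-[(3S,5S)-5-{[dimethyl(phenyl)silyl]methyl}-3,5-dimethyl-1,2-dioxolan-3-yl]acetate F1. The cis isomer is removed on silica. The enantiomers are parted by preparative chromatography on a polysaccharide carbamate chiral phase, where the phenylsilyl group helps detection and recognition. The route is rejoined at 10.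

**Step 5.** Once silicon carries acetate it is open to nucleophilic attack, and the C5–O1 bond lies beta to it. A Peterson-type elimination with opening of the ring may therefore overtake the 1,2-shift. Acid-promoted ionisation of the tertiary C5–O1 bond leads to the same loss.

The fallback brings the oxygen in with the alkene and drops the C–Si oxidation. Commercial 2-methylprop-2-en-1-ol is silylated (t-BuPh2SiCl, imidazole, CH2Cl2) to tert-butyl[(2-methylprop-2-en-1-yl)oxy]diphenylsilane F2. Setting out from 7, annulation with this alkene under the conditions of step 4 should give methyl 2-[(3R,5R)-5-{[(tert-butyldiphenylsilyl)oxy]methyl}-3,5-dimethyl-1,2-dioxolan-3-yl]acetate F3. If the less nucleophilic alkene does not respond, SnCl4 followed by chiral-phase separation is used instead. HF·pyridine in THF frees the alcohol without passing through an alkoxide, and the route is rejoined at 13.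

**Step 9.** The ylide may act as a base at C2 and start a retro-oxa-Michael opening of the ring. Addition to the neopentyl-like aldehyde may be slow. An alkoxide-like adduct next to the O–O bond may fragment.

The fallback installs the chain on the alkene before the ring is made, so no aldehyde is needed. It sets out from 16 and 1. Their Li2CuCl4-catalysed cross-coupling in THF at 0 °C should give (11-methyldodec-11-en-1-yl)benzene F4. Annulation of this 1,1-disubstituted alkene with 7 leads directly to 20, where the route is rejoined. The conditions are those of step 4, or SnCl4 with chiral-phase separation. The price is the loss of the beta-silicon activation and a small size difference between CH3 and the chain at C5. Chromatographic removal of the cis isomer must therefore be expected.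

Further compounds
F1 | step 4 | methyl 2-[(3S,5S)-5-{[dimethyl(phenyl)silyl]methyl}-3,5-dimethyl-1,2-dioxolan-3-yl]acetate | C[C@@]1(C[Si](C)(C)c2ccccc2)C[C@@](C)(CC(=O)OC)OO1
F2 | step 5 | tert-butyl[(2-methylprop-2-en-1-yl)oxy]diphenylsilane | C=C(C)CO[Si](c1ccccc1)(c1ccccc1)C(C)(C)C
F3 | step 5 | methyl 2-[(3R,5R)-5-{[(tert-butyldiphenylsilyl)oxy]methyl}-3,5-dimethyl-1,2-dioxolan-3-yl]acetate | C[C@]1(CO[Si](c2ccccc2)(c2ccccc2)C(C)(C)C)C[C@](C)(CC(=O)OC)OO1
F4 | step 9 | (11-methyldodec-11-en-1-yl)benzene | C=C(C)CCCCCCCCCCc1ccccc1
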